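All runs were computed with constants of no real substance, and the scatter is random.

Friday's run was charged as maple is, so we read maple's end straight from it: 58.3% at 20.0 min.

| flask | substrate | coupling partner | free catalyst | remark | time |
|---|---|---|---|---|---|
| Friday's | 0.10 M | 0.10 M | 2 mM | run made earlier |  |
| Monday's | 0.10 M | 0.067 M | 2 mM | run made earlier |  |
| Wednesday's | 0.10 M | 0.15 M | 2 mM | run made earlier |  |
| birch | 0.10 M | 0.100 M | 2.0 mM | one stirred flow tank at steady state, fed with the mixture as stated, mean residence time 20 min |  |
| ash | 0.10 M (fed, over 20.0 min) | 0.100 M | 2.0 mM | a stirred flask in which substrate is dosed at a steady rate over 20.0 min without added volume, worked up at 20 min | 20 min |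
| maple | 0.10 M | 0.100 M | 2.0 mM | a closed flask charged with all of it at once and left for 20 min | 20 min |
| cedar | 0.10 M | 0.100 M | 2.0 mM | a single well-mixed tank run continuously and read at steady state, 100 min in it on average |  |

| run | time / min | product / % |
|---|---|---|
| Friday's | 1.50 | 5.4 |
| Friday's | 3.00 | 11.0 |
| Friday's | 6.00 | 21.4 |
| Friday's | 10.0 | 34.2 |
| Friday's | 20.0 | 58.3 |
| Monday's | 2.00 | 5.7 |
| Monday's | 5.00 | 15.9 |
| Monday's | 10.0 | 29.5 |
| Monday's | 15.0 | 40.9 |
| Monday's | 20.0 | 49.9 |
| Wednesday's | 4.00 | 16.2 |
| Wednesday's | 8.00 | 30.5 |
| Wednesday's | 12.0 | 43.2 |
| Wednesday's | 15.0 | 52.1 |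
| Wednesday's | 20.0 | 63.3 |

(scatter of a reading: 0.3 percentage points)

* the set-up with the highest amount of product at the outlet or at the end, in percent of the substrate put in ("none" if the first two lie within 2 percentage points) (birch / ash / maple / cedar / none)
* amount of product at the outlet or at the end, in percent of the substrate put in, birch
* amount of product at the outlet or at the end, in percent of the substrate put in, ash
* amount of product at the outlet or at the end, in percent of the substrate put in, maple
* amount of product at the outlet or at the end, in percent of the substrate put in, cedar

- the stated concentrations are those of everything mixed, before any reaction; amounts are the same in each set-up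
- the feed brings no volume worth counting
- the earlier runs were made in a closed, stirred flask

Substrate and coupling partner are charged at equal strength, so neither is the limiting reagent. We take them to fall together, so one balance serves both. In a tank at steady state, the product leaving equals the rate times the residence time.

So we need a rate. Between 10.0 min and 20.0 min, Friday's product rises by 0.0241 min⁻¹ of the charge, with 53.8% of the substrate left on average. Their quotient, 0.0448 min⁻¹, is our remainder constant: the rate per unit of substrate left.

In a tank, product over substrate left then equals this constant times the residence time. We assume the catalyst behaves in a tank as it does in Friday's flask. For birch this gives 47.3%. For cedar it gives 81.8%.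

The weak link is cedar, which lies above Friday's last reading. So we test the constant along Friday's run. Over the first 3.00 min it reads 0.0388 min⁻¹. From 6.00 min to 10.0 min it reads 0.0443 min⁻¹, higher, and it then stays level with the late value. Cedar with the starting constant gives 79.5%, so we commit to cedar between that figure and 81.8%. Ash is dosed, so this tank balance does not reach it.

The forecast gives birch 47%, ash 37%, maple 58.3% and cedar 83%, with cedar best. Its cedar stands above ours, and it warns: "This extrapolates to low concentrations and assumes the catalyst survives".

The flasks give birch 46.9%, ash 41.8%, maple 58.3% and cedar 78.4%, so cedar is highest.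

catalyst intermediate B ⇌ released group + catalyst intermediate C (K = 0.170 M, k = 3.80 s⁻¹); catalyst intermediate D → free catalyst + product (k = 0.140 s⁻¹); catalyst intermediate B → spent catalyst (k = 4.31 × 10⁻⁴ s⁻¹); coupling partner + free catalyst ⇌ catalyst intermediate A (K = 140 M⁻¹, k = 1.57 M⁻¹ s⁻¹); catalyst intermediate A → catalyst intermediate B (k = 0.135 s⁻¹); substrate + catalyst intermediate C ⇌ catalyst intermediate D (K = 11.0 M⁻¹, k = 5.80 M⁻¹ s⁻¹) Cedar's tank holds 0.0215 M of substrate and 0.0200 M of coupling partner. Cedar's own remainder constant, with 21.5% of its substrate left, is 0.0366 min⁻¹, lower than Friday's, and its 78.4% stands below our span. For cedar to fall to maple's yield, its constant would have to read 0.0140 min⁻¹.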